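The target in this flask competes with the other capture product, and what you carry is how their ratio follows the substrate charge.

| flask | substrate | second nucleophile | solid first nucleophile | remark | time |
|---|---|---|---|---|---|
| gamma | 0.028 M | 1.5 equiv | 0.60 equiv | run made earlier |  |
| theta | 0.044 M | 1.5 equiv | 0.60 equiv | run made earlier |  |
| delta | 0.020 M | 1.5 equiv | 1.2 equiv | run made earlier |  |
| flask | 0.020 M | 1.50 equiv | 0.600 equiv |  | 8.0 min |

| run | time / min | other capture product / % | target / % | substrate / % |
|---|---|---|---|---|
| gamma | 1.33 | 21 | 17 | 34 |
| gamma | 3.00 | 22 | 21 | 7 |
| gamma | 6.00 | 21 | 22 | 3 |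
| gamma | 10.0 | 22 | 23 | 1 |
| theta | 2.50 | 31 | 17 | 10 |
| theta | 5.00 | 29 | 18 | 1 |
| theta | 8.00 | 35 | 18 | 0 |
| theta | 10.0 | 30 | 19 | 2 |
| delta | 0.833 | 9 | 12 | 51 |
| delta | 2.00 | 18 | 17 | 17 |
| delta | 4.00 | 19 | 22 | 3 |
| delta | 10.0 | 18 | 23 | 1 |

(standard deviation of a reading: 2 percentage points)

- at the start none of the solid first nucleophile is in solution

1. ratio of other capture product to target at 4.0 s
2. ratio of other capture product to target at 40 s
3. ratio of other capture product to target at 8.0 min
4. which of other capture product and target there is more of at 8.0 min

Start at the end of the runs. At the last reading, the theta run gives a ratio of other capture product to target of 1.58 and the gamma run 0.957, so the ratio rises with substrate. Suppose both nucleophiles share one intermediate. The ratio is then a selectivity factor times c(second nucleophile) over c(first nucleophile). Freeze c(first nucleophile) at a saturation level and take c(second nucleophile) from its charge, and the ratio goes with c(substrate).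

Theta then gives 35.9 M⁻¹: this final ratio per molar of substrate, at 1.50 equiv of second nucleophile, is the capture slope. Gamma gives 34.2 M⁻¹, and delta, with twice the solid, gives 39.1 M⁻¹, with readings scattering by 2 percentage points.

Now run the flask slowly. In the first instants c(first nucleophile) is zero and climbing, so the ratio starts high, and no reading says how high. In the middle, delta's first reading gives a substrate half-life of 0.857 min, and its ratio there is already 0.750, so I expect the flask near its end value by 40 s. By 8.0 min that half-life leaves 0.155% of the substrate. My end ratio is 0.718, with the target ahead.

The forecast says 8, 1.5 and 0.87, with target ahead; for the two early ratios its ground is that “Early on, little first nucleophile has dissolved, so other capture should dominate”. It stands above my reckoning at 40 s, 1.5 against my 0.718.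

The flask gives 1.39, 0.852 and 0.791, with target ahead, 23.4% against 18.5%.

    substrate → intermediate (k = 0.0140 s⁻¹)
    first nucleophile + intermediate → target (k = 430 M⁻¹ s⁻¹)
    second nucleophile + intermediate → other capture product (k = 92.0 M⁻¹ s⁻¹)
    intermediate → solvolysis product (k = 8.10 s⁻¹)
    solid first nucleophile ⇌ first nucleophile, rate k5*(cs5 - [first nucleophile]) while solid is left; crystals form when [first nucleophile] > cs5 (solubility = 7.90 mM, k = 0.550 s⁻¹)

The capture slope's 0.718 stands against 0.791 in this flask, where c(first nucleophile) reads 0.00784 M at 0.800 min and 0.00732 M at 8.00 min. The neighbouring flask has 0.080 M of substrate, with the same equivalents, loadings and time. There the slope gives 2.87, and that flask gives 2.86, with 44.9% of other capture product against 15.7% of target. Its c(first nucleophile) stands at 0.00790 M, with 57.3% of its solid charge left.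

The data were computed for substances that don't exist; the scatter is artificial.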